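The readings were computed with made-up constants.

A first-order plot that steepens early tempts one to read chains growing without end, and the meeting on this flask opened on that pitfall.

| setting | ash | flask |
|---|---|---|
| free monomer | 0.50 M | 0.50 M |
| initiator | 33 mM | 22 mM |
| remark | run made earlier |  |
| time |  | 6.0 h |

- ash (time / min: monomer in chains / %, free monomer / %): 8.00: 0, 99.5; 20.0: 1.2, 98.6; 50.0: 8.2, 92.8; 120: 25.4, 75.3

(scatter of a reading: 1 percentage point)

1. average number of monomer units in a chain (chains begun, living or dead) at 6.0 h
2. part of the free monomer that has reacted at 6.0 h

- the average divides the monomer in chains by the number of chains begun, living and dead together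
- the earlier runs do not show the number of chains; that part of a forecast is a guess
- no earlier run changes the charge of initiator; that part of a forecast is a guess

The forecaster reported 54% reacted and a dp of 12.5, holding that “Initiator is fully used by 6 h.”

I, taking the minutes, argued a reckoning of my own, supposing that living ends die in pairs. With the living end taken as settled (quasi-steady state) and initiator held at its charge, the reciprocal square root of the fraction of free monomer left climbs steadily from one. The ash run reads 0.0980 h⁻¹, the clock rate, the rise of that root per hour between its last two readings. Its line starts after a read run-in of 0.445 h. Time in the flask counts by the root of the ratio of charge products, 0.816, with initiator held at its charge. The flask's run-in of 0.545 h is shorter than the 6.0 h asked, so I reckoned it settled after that. My estimate was thus 48.5% free, so my c is 51.5%, below the forecast. The ash run shows no number of chains, so I entered no dp.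

The flask gives a dp of 30.5 and c of 50.9%, with 62% of its initiator left at 6.00 h.

    2 living end → dead end (k = 230 M⁻¹ h⁻¹)
    free monomer + initiator → living end + monomer in chains (k = 0.220 M⁻¹ h⁻¹)
    free monomer + living end → monomer in chains + living end, rate k3*[living end]*[free monomer] (k = 74.0 M⁻¹ h⁻¹)

The forecast and the flask part on dp, 12.5 against 30.5, while the clock's 48.5% stands against 49.1% of free monomer in the flask. The neighbouring flask is charged with 0.12 M of free monomer and the same initiator. Its time factor is 0.400, lower than the flask's, and its run-in of 1.11 h is longer. The same clock rate of 0.0980 h⁻¹ reckons 70.4% free at 6.0 h. That neighbouring flask gives a dp of 13.5 and holds 68.7% of its free monomer at 6.00 h.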